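## The problem

The target is an acorane-type spiro[4.5]decene in which a cyclopentane (ring A, C1–C5) and a cyclohexene (ring B, C5–C10) share only the quaternary carbon C5, so no ring fusion can pass stereochemistry from one ring to the other. Five stereocentres have to be set: C1 (side chain), C5 (spiro) and C4 (methyl) are contiguous in ring A, C11 is an acyclic methine next to C1, and C9 (acyloxy) sits in ring B, insulated from the rest by C5. C4 can be made by asymmetric catalysis in an open-chain precursor and, being next to C5, can decide the face on which C5 becomes quaternary. C1 then has to be tied to C5, C11 can be reached only through allylic strain against C1 and C5, and C9 only through the different flanking of the two faces of ring B by C1–H and by the C4 methyl. The (Z)-γ-alkylidene butenolide will not survive hydride, hydrazine, strong base, one-electron reductants or ultraviolet light, the allylic ester at C9 is open to hydrolysis and ionisation, and C11 epimerises easily once C12 is an aldehyde, so the butenolide has to be made last. Ring B needs a 7-ene, an 8-methyl and a 9-oxygen, which is the 1,3-transposed form of an 8-methyl 7-ketone. The feature that opens the route is that C11 (on C1) and C6 (on C5) lie on the same face of ring A: a temporary C6–C11 bond would close a cyclobutane made of C5, C1, C11 and C6 that can only be cis-fused to ring A, and so would lock C1 against C5. With C7 as a ketone and C12 as an ester, this extra bond lies between two carbonyl groups, where one-electron reduction can cut it again and leave the spirocycle.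

## Retrosynthesis

The exocyclic C12=C double bond of the butenolide is cut first, giving aldehyde 23 and the commercial butenolide 24. Any earlier introduction would expose the dienyl lactone to the reductive and nucleophilic steps that ring B needs. The forward reaction must join a vinylogous enolate of 24 to C12 and eliminate to the Z alkene without epimerising C11.

The C9–O acyl bond of 23 is cut next, to hydroxy aldehyde 21 and acid 22. 21 is taken back through diol 20 to hydroxy ester 19. Acylating 19 directly would leave two esters that no reductant could tell apart, whereas 20 offers a primary and a hindered secondary alcohol that an oxoammonium oxidant can distinguish, so no protecting group is needed.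

The allylic alcohol of 19 (C7=C8, C9–OH) is the Wharton transposition product of epoxy ketone 18, which comes from enone 17 and that from saturated ketone 15. These are functional-group changes only, but they move the oxygen from C7, where the key step needs it, to C9, where the target has it. The forward sequence must dehydrogenate toward C8 and not C6, and epoxidise the face of ring B that is syn to C1.

In 15 a bond is added between C6 and C11, giving tricyclic keto ester 14; the C8 methyl is then removed to give photoadduct 12. Methylating at the tricyclic stage is preferred to methylating 15, because in 12 the only enolisable position is C8 and the ester has no α-hydrogen. The forward cleavage must break C6–C11 and no other bond and must protonate C11 from the face away from C5.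

Photoadduct 12 is cut at C5–C1 and C6–C11, giving enone 11 with a tethered E-enoate. This removes both rings of the cyclobutane/cyclopentane unit and four stereocentres and leaves one stereocentre, C4. A polar closure of C5–C1 alone would leave C1 uncontrolled, and the second bond is what fixes it. The forward photocycloaddition must take the straight rather than the crossed course and must use one face of C5.

Enone 11 is the hydrolysis product of dienyl ether 9, which is cut at C1–C2 into the terminal alkene of diene 6 and bromoacrylate 7. This sp3–sp2 coupling uses the vinyl group that the next disconnection leaves behind, and it brings in C1, C11, the C11 methyl and C12 with the E geometry already set.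

Diene 6 is the Birch product of arene 5, whose C4–CH3 bond is cut in the SN2' sense to cinnamyl bromide 4. 4 comes from alcohol 3 and that from the commercial acid 1. The forward allylic alkylation must be branched-selective and enantioselective, and this single event supplies all the absolute stereochemistry of the route.

## Roads not taken

Alternative 1: The cut is made in ring B. C9 is taken out as carbon monoxide and C8–C9 and C9–C10 are broken, leading to spiro vinylcyclopropane A1, in which C5, C6 and C10 form the three-membered ring and C6 carries the propenyl group. In the forward step Fe(CO)5 under irradiation would open C6–C10, insert CO and, after base-mediated conjugation, give enone A2.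
- Merits: A2 already has the carbonyl at C9, the methyl at C8 and the alkene at C7=C8. Ring B of the target is then one 1,2-reduction (for which reagent control is available) and one acylation away, and C11 arrives settled. In both respects this road is better than the chosen one, which spends steps 8 and 10–12 moving functionality from C7 to C9 and sets C11 by an enolate protonation.
- Weak points: C1, C4, C5 and C11 must all be built into A1 beforehand. The spiro centre would have to come from cyclopropanation of an exocyclic alkene flanked by C1 and C4, which is the same facial problem the chosen plan solves with a tether. The metal must open C6–C10 and not the more substituted C5–C6 bond, which would give a fused skeleton. A volatile toxic metal carbonyl is used in stoichiometric amount.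
- Comparison: the chosen plan sets against this that C5 and C1 are formed together under the control of C4 alone, from a precursor (11) six steps from a commodity acid.

Alternative 2: Both rings are cut at once. C5–C6 and C1–C5 are disconnected, leading to the acyclic (2Z)-configured farnesyl-type ester A3 with a terminal allylsilane. In the forward step, ionisation inside a confined chiral Brønsted acid would close the six-membered ring (C5–C6), a 1,2-hydride shift would move hydrogen from C5 to C4, and the allylsilane would capture the C5 cation (C1–C5) to give diene A4.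
- Merits: no road to the carbon skeleton is shorter. One catalytic step makes two rings and three stereocentres without protecting groups, which beats the seven steps to 12 outright.
- Weak points: the three stereocentres depend on the folding of a flexible cation in the catalyst pocket, with elimination and other ring closures competing. A4 carries no heteroatom: C9 would need an allylic oxidation that has to choose among several allylic positions and two faces, and C11 would have to be created by hydroboration of the isopropenyl group under acyclic control.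
- Comparison: the chosen plan sets against the brevity of this road that the C7 ketone and the C12 ester are in place when the rings form, and that each stereochemical outcome follows from a simple conformational or ring-strain argument.

Alternative 3: The cut is the C4–C5 bond. C4 is reattached to C1, giving cyclobutanol A5, a 3-(1-hydroxy-2-methylcyclobutyl)cyclohex-2-enone. In the forward step the iminium ion of A5 lets C4 migrate from C1 to C5 (a vinylogous α-ketol shift driven by cyclobutane strain), and hydrolysis gives spiro dione A6.
- Merits: the step is thermal and catalytic, the migrating carbon keeps its configuration, and a chiral amine could control the spiro centre. The ring-B carbonyl of A6 can be taken as C9, so oxygen sits where the target needs it and ring B would need only methylation, dehydrogenation and reduction. On ring B this is better than the chosen plan, and it reaches the spirocycle in no more steps.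
- Weak points: C1 emerges as a ketone. The whole side chain must then be attached to a neopentyl cyclopentanone next to the quaternary centre, and C1 and C11 set afterwards by reactions whose facial preference rests on the small difference between C6 and C10. The two ketones must also be told apart.
- Comparison: the chosen plan fixes C1 in the same step as C5 and brings C11 and C12 in with the alkene partner.

Key step: step 7

Remark: locants C1–C12 are those of the target throughout (C12 is the carbon that ends as the ylidene CH); only the names of 12 and 14 use von Baeyer locants.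
Remark: closed-shell species that build up in the flask before the next reagent acts are numbered; ketyls, diradicals, samarium enolates and the Wharton hydrazone are treated as mechanism.
Remark: (R,R)-Taniaphos is assumed to give S at C4, as with unsubstituted cinnamyl bromide; if the sense proves opposite the antipodal ligand is used.
Remark: 14 and 15 are mixtures of C8 epimers, which converge when C8 becomes sp2 in step 10; 12 is drawn with the enoate geometry retained at C11, and its C11 epimer would converge in step 9.

Step 1
Reactants: 1 (E)-3-(3-methoxyphenyl)prop-2-enoic acid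
Product: 3 (E)-3-(3-methoxyphenyl)prop-2-en-1-ol, via mixed carbonic anhydride 2 (not isolated)
Conditions: ClCO2Et, Et3N, THF, −10 °C; then NaBH4, H2O, 0 °C
Reagents that add atoms: ethyl chloroformate, CCOC(=O)Cl (its atoms stay only in intermediate 2)
Why: The acid is activated as the mixed carbonic anhydride and NaBH4 reduces the more electrophilic acyl carbonyl to the primary alcohol (mixed-anhydride reduction); the conjugated E alkene is not touched under these conditions.

Step 2
Reactants: 3 (E)-3-(3-methoxyphenyl)prop-2-en-1-ol
Product: 4 1-[(E)-3-bromoprop-1-en-1-yl]-3-methoxybenzene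
Conditions: PBr3, Et2O, 0 °C
Reagents that add atoms: phosphorus tribromide, BrP(Br)Br
Why: PBr3 converts the primary allylic alcohol into the bromide by SN2 displacement of a phosphite leaving group; the conjugated primary E bromide is also the thermodynamic allylic isomer.

Step 3
Reactants: 4 1-[(E)-3-bromoprop-1-en-1-yl]-3-methoxybenzene
Product: 5 1-[(2S)-but-3-en-2-yl]-3-methoxybenzene
Conditions: MeMgBr, CuBr·SMe2 (cat.), (R,R)-Taniaphos (C43H39FeNP2, cat.), CH2Cl2, −75 °C
Reagents that add atoms: methylmagnesium bromide, C[Mg]Br
Why: Copper-catalysed asymmetric allylic alkylation: the chiral methylcopper species attacks the cinnamyl bromide in the SN2' sense to give the branched alkene, and the ferrocenyl diphosphine sets C4 as S; cinnamyl bromides with methyl Grignard reagent are the standard substrates of this reaction.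

Step 4
Reactants: 5 1-[(2S)-but-3-en-2-yl]-3-methoxybenzene
Product: 6 1-[(2S)-but-3-en-2-yl]-5-methoxycyclohexa-1,4-diene
Conditions: Li, NH3 (l), t-BuOH, THF, −78 °C
Reagents that add atoms: none
Why: Birch reduction of a 3-alkylanisole leaves methoxy and alkyl on the two remaining double bonds, giving the 1-methoxy-5-alkylcyclohexa-1,4-diene; the isolated vinyl group is not reduced, and tert-butanol keeps the amide concentration low so that the C4–H bond is not deprotonated.

Step 5
Reactants: 6 1-[(2S)-but-3-en-2-yl]-5-methoxycyclohexa-1,4-diene; 7 methyl (E)-3-bromo-2-methylprop-2-enoate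
Product: 9 methyl (2E,6S)-6-(5-methoxycyclohexa-1,4-dien-1-yl)-2-methylhept-2-enoate, via B-alkyl-9-BBN borane 8 (not isolated)
Conditions: 9-BBN, THF, 0 °C to rt; then 7, PdCl2(dppf) (cat.), K3PO4, DMF/H2O, rt
Reagents that add atoms: 9-borabicyclo[3.3.1]nonane, B1C2CCCC1CCC2 (boron stays only in intermediate 8)
Why: 9-BBN hydroborates only the monosubstituted alkene (anti-Markovnikov) and leaves the enol ether and the trisubstituted ring alkene; the B-alkyl Suzuki–Miyaura coupling then joins C2 to C1 with retention of the E geometry of the bromoacrylate.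

Step 6
Reactants: 9 methyl (2E,6S)-6-(5-methoxycyclohexa-1,4-dien-1-yl)-2-methylhept-2-enoate
Product: 11 methyl (2E,6S)-2-methyl-6-(3-oxocyclohex-1-en-1-yl)hept-2-enoate, via β,γ-unsaturated ketone 10 (not isolated)
Conditions: 1 M HCl, THF, rt
Reagents that add atoms: water, O
Why: Aqueous acid hydrolyses the enol ether to the β,γ-unsaturated ketone, which conjugates through the ring dienol to the 3-alkylcyclohex-2-enone; the methyl enoate is stable to dilute acid at room temperature and the C4–H bond is not on the isomerisation path.

Step 7
Reactants: 11 methyl (2E,6S)-2-methyl-6-(3-oxocyclohex-1-en-1-yl)hept-2-enoate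
Product: 12 methyl (1R,2S,5S,6R,7S)-2,6-dimethyl-8-oxotricyclo[5.4.0.0^1,5]undecane-6-carboxylate
Conditions: hν (λ > 350 nm, uranium-glass filter), CH2Cl2 (0.01 M, degassed), 0 °C
Reagents that add atoms: none
Why: Excitation and intersystem crossing give the triplet enone, whose β-carbon C5 bonds to C1 and closes ring A by a 5-exo (1,5, rule-of-five) radical closure; the resulting 1,4-diradical (α-keto radical at C6, ester-stabilised tertiary radical at C11) spin-inverts and collapses by C6–C11 bonding, a radical combination that closes the four-membered ring. The closest known reaction type is the intramolecular enone–olefin [2+2] photocycloaddition of 3-(pent-4-enyl)cyclohex-2-enones, which gives such straight adducts. C5 is controlled by C4: allylic 1,3-strain keeps the C4–H bond eclipsed with C5=C6, so the tether reaches one face and the C4 methyl ends cis to C10. C1 is controlled by ring strain, since the cyclobutane can only be cis-fused to the new five-membered ring, which places C11 on the C6 face of ring A. C6 follows from the cis six/four fusion, and C11 follows the enoate geometry only if collapse outruns bond rotation, which is immaterial because C11 is reset in step 9. The step needs facial selectivity at C5 and the straight rather than the crossed course; the first rests on the single allylic stereocentre, the second on the three-atom tether. Irradiation above 350 nm keeps the saturated ketone product out of secondary photochemistry.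

Step 8
Reactants: 12 methyl (1R,2S,5S,6R,7S)-2,6-dimethyl-8-oxotricyclo[5.4.0.0^1,5]undecane-6-carboxylate
Product: 14 methyl (1R,2S,5S,6R,7S)-2,6,9-trimethyl-8-oxotricyclo[5.4.0.0^1,5]undecane-6-carboxylate (methyl on target C8; C8 epimers), via lithium enolate 13 (not isolated)
Conditions: LiN(i-Pr)2, THF, −78 °C; then MeI, −78 to −30 °C
Reagents that add atoms: iodomethane, CI; lithium diisopropylamide, [Li]N(C(C)C)C(C)C (lithium stays only in intermediate 13)
Why: Kinetic deprotonation can occur only at C8, because C6 is a hindered cyclobutane methine between two quaternary carbons and the ester has no α-hydrogen at this stage; alkylation of the lithium enolate with iodomethane installs the C8 methyl, whose configuration is immaterial.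

Step 9
Reactants: 14 methyl (1R,2S,5S,6R,7S)-2,6,9-trimethyl-8-oxotricyclo[5.4.0.0^1,5]undecane-6-carboxylate
Product: 15 methyl (2S)-2-[(1R,4S,5R)-4,8-dimethyl-7-oxospiro[4.5]decan-1-yl]propanoate (C8 epimers)
Conditions: SmI2, HMPA, MeOH, THF, −78 to 0 °C
Reagents that add atoms: none
Why: Electron transfer to the ketone gives the C7 ketyl, which opens the cyclobutane by β-scission of C6–C11 (cyclobutylcarbinyl opening, driven by strain release and by the ester-stabilised tertiary radical at C11, whereas C5–C6 scission would give an unstabilised radical); a second electron gives the ester enolate. Methanol should protonate C11 on the face away from C5 and the just-released C6 while allylic 1,3-strain holds C1–H in the enolate plane, which corresponds to 11S; the reaction type is the SmI2 reductive fragmentation of cyclobutyl ketones and γ-keto esters.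

Step 10
Reactants: 15 methyl (2S)-2-[(1R,4S,5R)-4,8-dimethyl-7-oxospiro[4.5]decan-1-yl]propanoate
Product: 17 methyl (2S)-2-[(1R,4S,5R)-4,8-dimethyl-7-oxospiro[4.5]dec-8-en-1-yl]propanoate, via trimethylsilyl enol ether 16 (not isolated)
Conditions: TMSCl, NaI, Et3N, MeCN, rt; then Pd(OAc)2, MeCN, rt
Reagents that add atoms: chlorotrimethylsilane, C[Si](C)(C)Cl (silicon stays only in intermediate 16)
Why: Equilibrating silylation gives the more substituted C7=C8 enol ether, and Saegusa–Ito oxidation (palladation at C8, β-hydride elimination from C9) gives the endocyclic 2-methyl enone; any enol ether toward C6 cannot be dehydrogenated because C5 is quaternary and simply returns the ketone.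

Step 11
Reactants: 17 methyl (2S)-2-[(1R,4S,5R)-4,8-dimethyl-7-oxospiro[4.5]dec-8-en-1-yl]propanoate
Product: 18 methyl (2S)-2-[(1R,4S,5R,8S,9S)-8,9-epoxy-4,8-dimethyl-7-oxospiro[4.5]decan-1-yl]propanoate
Conditions: H2O2 (30% aq), NaOH, MeOH, 0 °C
Reagents that add atoms: hydrogen peroxide, OO
Why: Weitz–Scheffer nucleophilic epoxidation of a 2-methylcyclohex-2-enone, as with carvone; hydroperoxide should add axially to C9 on the face of ring B flanked only by C1–H (the C1 side chain points toward C6) and not on the face covered by C4 and its methyl, which is cis to C10, and the enolate closes the epoxide on the same face.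

Step 12
Reactants: 18 methyl (2S)-2-[(1R,4S,5R,8S,9S)-8,9-epoxy-4,8-dimethyl-7-oxospiro[4.5]decan-1-yl]propanoate
Product: 19 methyl (2S)-2-[(1R,4S,5S,9S)-9-hydroxy-4,8-dimethylspiro[4.5]dec-7-en-1-yl]propanoate
Conditions: N2H4·H2O, AcOH (cat.), MeOH, 0 °C to rt
Reagents that add atoms: none
Why: Wharton transposition: the hydrazone opens the epoxide to a vinyl diazene that loses N2, which moves the alkene to C7=C8 and leaves the C9–O bond, and hence the C9 configuration, untouched; the hindered methyl ester is not attacked by hydrazine at this temperature.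

Step 13
Reactants: 19 methyl (2S)-2-[(1R,4S,5S,9S)-9-hydroxy-4,8-dimethylspiro[4.5]dec-7-en-1-yl]propanoate
Product: 20 (2S)-2-[(1R,4S,5S,9S)-9-hydroxy-4,8-dimethylspiro[4.5]dec-7-en-1-yl]propan-1-ol
Conditions: LiAlH4, THF, 0 °C
Reagents that add atoms: none
Why: Hydride reduction of the ester to the primary alcohol; no other reducible group is present and no stereocentre is at risk.

Step 14
Reactants: 20 (2S)-2-[(1R,4S,5S,9S)-9-hydroxy-4,8-dimethylspiro[4.5]dec-7-en-1-yl]propan-1-ol
Product: 21 (2S)-2-[(1R,4S,5S,9S)-9-hydroxy-4,8-dimethylspiro[4.5]dec-7-en-1-yl]propanal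
Conditions: TEMPO (cat.), PhI(OAc)2, CH2Cl2, rt
Reagents that add atoms: none
Why: Oxoammonium oxidation is selective for the primary alcohol over the hindered secondary allylic one and is not basic, so C11 next to the new aldehyde should keep its configuration.

Step 15
Reactants: 21 (2S)-2-[(1R,4S,5S,9S)-9-hydroxy-4,8-dimethylspiro[4.5]dec-7-en-1-yl]propanal; 22 3-phenylpropanoic acid
Product: 23 (1R,4S,5S,9S)-4,8-dimethyl-1-[(2S)-1-oxopropan-2-yl]spiro[4.5]dec-7-en-9-yl 3-phenylpropanoate
Conditions: DCC, DMAP (cat.), CH2Cl2, 0 °C to rt
Reagents that add atoms: none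
Why: Steglich esterification acylates the C9 alcohol with retention, since the C9–O bond is not broken; the aldehyde is inert to carbodiimide and to catalytic DMAP at this temperature.

Step 16
Reactants: 23 (1R,4S,5S,9S)-4,8-dimethyl-1-[(2S)-1-oxopropan-2-yl]spiro[4.5]dec-7-en-9-yl 3-phenylpropanoate; 24 3-methylfuran-2(5H)-one
Product: 27 (1R,4S,5S,9S)-4,8-dimethyl-1-[(1Z,2S)-1-(4-methyl-5-oxofuran-2(5H)-ylidene)propan-2-yl]spiro[4.5]dec-7-en-9-yl 3-phenylpropanoate, via silyloxyfuran 25 (not isolated), via silylated aldol adduct 26 (not isolated)
Conditions: TBSOTf, i-Pr2NEt, CH2Cl2, 0 °C (24 only); then 23, −78 °C; then DBU, −78 °C to rt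
Reagents that add atoms: tert-butyldimethylsilyl triflate, CC(C)(C)[Si](C)(C)OS(=O)(=O)C(F)(F)F (silicon stays only in intermediates 25 and 26)
Why: Vinylogous Mukaiyama aldol addition of the silyloxyfuran, formed before the aldehyde is added, gives the silylated adduct, and DBU then eliminates silanol from the γ-position (E1cB through the furanolate) to give the γ-alkylidene butenolide. The Z isomer, which keeps C11 away from the ring C–H, is the favoured product of this one-pot protocol, and the two new sp3 centres of 26 are erased.

Compound list
1 | (E)-3-(3-methoxyphenyl)prop-2-enoic acid | COc1cccc(/C=C/C(O)=O)c1 | starting material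
2 | ethyl carbonic (E)-3-(3-methoxyphenyl)prop-2-enoic anhydride | CCOC(=O)OC(=O)/C=C/c1cccc(OC)c1 | intermediate
3 | (E)-3-(3-methoxyphenyl)prop-2-en-1-ol | COc1cccc(/C=C/CO)c1 | intermediate
4 | 1-[(E)-3-bromoprop-1-en-1-yl]-3-methoxybenzene | COc1cccc(/C=C/CBr)c1 | intermediate
5 | 1-[(2S)-but-3-en-2-yl]-3-methoxybenzene | C=C[C@H](C)c1cccc(OC)c1 | intermediate
6 | 1-[(2S)-but-3-en-2-yl]-5-methoxycyclohexa-1,4-diene | C=C[C@H](C)C1=CCC=C(OC)C1 | intermediate
7 | methyl (E)-3-bromo-2-methylprop-2-enoate | COC(=O)/C(C)=C/Br | starting material
8 | 9-[(3S)-3-(5-methoxycyclohexa-1,4-dien-1-yl)butyl]-9-borabicyclo[3.3.1]nonane | B1(CC[C@H](C)C2=CCC=C(OC)C2)C3CCCC1CCC3 | intermediate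
9 | methyl (2E,6S)-6-(5-methoxycyclohexa-1,4-dien-1-yl)-2-methylhept-2-enoate | COC(=O)/C(C)=C/CC[C@H](C)C1=CCC=C(OC)C1 | intermediate
10 | methyl (2E,6S)-2-methyl-6-(5-oxocyclohex-1-en-1-yl)hept-2-enoate | COC(=O)/C(C)=C/CC[C@H](C)C1=CCCC(=O)C1 | intermediate
11 | methyl (2E,6S)-2-methyl-6-(3-oxocyclohex-1-en-1-yl)hept-2-enoate | COC(=O)/C(C)=C/CC[C@H](C)C1=CC(=O)CCC1 | intermediate
12 | methyl (1R,2S,5S,6R,7S)-2,6-dimethyl-8-oxotricyclo[5.4.0.0^1,5]undecane-6-carboxylate (cyclobutane C5–C1–C11–C6, C4 methyl cis to C10) | COC(=O)[C@]1(C)[C@H]2CC[C@H](C)[C@@]2(CCCC3=O)[C@@H]13 | intermediate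
13 | lithium enolate of 12 (C7–OLi, C7=C8) | COC(=O)[C@]1(C)[C@H]2CC[C@H](C)[C@@]2(CCC=C3O[Li])[C@@H]13 | intermediate
14 | methyl (1R,2S,5S,6R,7S)-2,6,9-trimethyl-8-oxotricyclo[5.4.0.0^1,5]undecane-6-carboxylate (methyl on target C8, both C8 epimers) | COC(=O)[C@]1(C)[C@H]2CC[C@H](C)[C@@]2(CCC(C)C3=O)[C@@H]13 | intermediate
15 | methyl (2S)-2-[(1R,4S,5R)-4,8-dimethyl-7-oxospiro[4.5]decan-1-yl]propanoate (both C8 epimers) | COC(=O)[C@@H](C)[C@H]1CC[C@H](C)[C@@]12CC(=O)C(C)CC2 | intermediate
16 | methyl (2S)-2-[(1R,4S,5R)-4,8-dimethyl-7-(trimethylsilyloxy)spiro[4.5]dec-7-en-1-yl]propanoate | COC(=O)[C@@H](C)[C@H]1CC[C@H](C)[C@@]12CC(O[Si](C)(C)C)=C(C)CC2 | intermediate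
17 | methyl (2S)-2-[(1R,4S,5R)-4,8-dimethyl-7-oxospiro[4.5]dec-8-en-1-yl]propanoate | COC(=O)[C@@H](C)[C@H]1CC[C@H](C)[C@@]12CC(=O)C(C)=CC2 | intermediate
18 | methyl (2S)-2-[(1R,4S,5R,8S,9S)-8,9-epoxy-4,8-dimethyl-7-oxospiro[4.5]decan-1-yl]propanoate (epoxide on the ring-B face syn to C1) | COC(=O)[C@@H](C)[C@H]1CC[C@H](C)[C@@]12CC(=O)[C@@]3(C)O[C@H]3C2 | intermediate
19 | methyl (2S)-2-[(1R,4S,5S,9S)-9-hydroxy-4,8-dimethylspiro[4.5]dec-7-en-1-yl]propanoate | COC(=O)[C@@H](C)[C@H]1CC[C@H](C)[C@@]12CC=C(C)[C@@H](O)C2 | intermediate
20 | (2S)-2-[(1R,4S,5S,9S)-9-hydroxy-4,8-dimethylspiro[4.5]dec-7-en-1-yl]propan-1-ol | OC[C@@H](C)[C@H]1CC[C@H](C)[C@@]12CC=C(C)[C@@H](O)C2 | intermediate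
21 | (2S)-2-[(1R,4S,5S,9S)-9-hydroxy-4,8-dimethylspiro[4.5]dec-7-en-1-yl]propanal | O=C[C@@H](C)[C@H]1CC[C@H](C)[C@@]12CC=C(C)[C@@H](O)C2 | intermediate
22 | 3-phenylpropanoic acid | OC(=O)CCc1ccccc1 | starting material
23 | (1R,4S,5S,9S)-4,8-dimethyl-1-[(2S)-1-oxopropan-2-yl]spiro[4.5]dec-7-en-9-yl 3-phenylpropanoate | O=C[C@@H](C)[C@H]1CC[C@H](C)[C@@]12CC=C(C)[C@@H](OC(=O)CCc3ccccc3)C2 | intermediate
24 | 3-methylfuran-2(5H)-one | CC1=CCOC1=O | starting material
25 | tert-butyldimethyl[(3-methylfuran-2-yl)oxy]silane | Cc1ccoc1O[Si](C)(C)C(C)(C)C | intermediate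
26 | (1R,4S,5S,9S)-1-[(2S)-1-(tert-butyldimethylsilyloxy)-1-(4-methyl-5-oxo-2,5-dihydrofuran-2-yl)propan-2-yl]-4,8-dimethylspiro[4.5]dec-7-en-9-yl 3-phenylpropanoate (mixture at the two new centres) | CC1=CC(OC1=O)C(O[Si](C)(C)C(C)(C)C)[C@@H](C)[C@H]2CC[C@H](C)[C@@]23CC=C(C)[C@@H](OC(=O)CCc4ccccc4)C3 | intermediate
27 | (1R,4S,5S,9S)-4,8-dimethyl-1-[(1Z,2S)-1-(4-methyl-5-oxofuran-2(5H)-ylidene)propan-2-yl]spiro[4.5]dec-7-en-9-yl 3-phenylpropanoate (CNP0260277.1) | CC1=C/C(=C/[C@@H](C)[C@H]2CC[C@H](C)[C@@]23CC=C(C)[C@@H](OC(=O)CCc2ccccc2)C3)OC1=O | target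

Total step count: 16. Longest linear sequence: 16 steps (1 to 27; 7, 22 and 24 are purchased).

Steps least certain to work

Step 7 (key step). The 1,4-diradical may revert or disproportionate instead of closing the congested C6–C11 bond, and the single stereocentre C4 may not fully differentiate the faces of C5. Either would cost material or open the C1/C5-epimeric series. The fallback sets out from 11 and forms C5–C1 without the sacrificial bond, by intramolecular reductive coupling of the two β-carbons (SmI2, HMPA, t-BuOH, THF; the electrohydrocyclisation type of reaction). This would give methyl (2S)-2-[(1R,4S,5R)-4-methyl-7-oxospiro[4.5]decan-1-yl]propanoate F1. Chelation of trivalent samarium between the C7 enolate oxygen and the ester is counted on to hold C11 on the C6 side, which is less secure than the ring constraint of the photoadduct. Kinetic deprotonation of F1 with LiN(i-Pr)2 away from the quaternary C5 gives the lithium C7=C8 enolate of F1 F2, and iodomethane then returns the route to 15.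

Step 9. Protonation of the ester enolate may show poor facial selectivity, because the preference rests on an acyclic conformational argument, and excess reductant may also reduce the liberated ketone. The fallback sets out from 15 as a mixture of C11 epimers and replaces kinetic control by separation and recycling. The 11R epimer of 15, methyl (2R)-2-[(1R,4S,5R)-4,8-dimethyl-7-oxospiro[4.5]decan-1-yl]propanoate F3, is carried with 15 through steps 10–12. On the way it passes the 11R trimethylsilyl enol ether F4, the 11R enone methyl (2R)-2-[(1R,4S,5R)-4,8-dimethyl-7-oxospiro[4.5]dec-8-en-1-yl]propanoate F5 and the 11R epoxy ketone F6. At the hydroxy ester stage only C11 differs, so methyl (2R)-2-[(1R,4S,5S,9S)-9-hydroxy-4,8-dimethylspiro[4.5]dec-7-en-1-yl]propanoate F7 is separated from 19. F7 is then re-equilibrated at C11 with NaOMe in MeOH (C11 is the only acidic stereocentre) and separated again, and the route is rejoined at 19.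

Step 11. The two faces of the enone differ only by C1–H against the C4 methyl two bonds away, so the facial selectivity of hydroperoxide addition may be poor. The fallback sets out from 17 and makes the sequence stereoconvergent. The (8R,9R)-epoxy ketone F8 formed beside 18 gives, in the Wharton step, methyl (2S)-2-[(1R,4S,5S,9R)-9-hydroxy-4,8-dimethylspiro[4.5]dec-7-en-1-yl]propanoate F9, which is separated from 19. Mitsunobu reaction of F9 with 4-nitrobenzoic acid (PPh3, DIAD) inverts C9 to give (1R,4S,5S,9S)-1-[(2S)-1-methoxy-1-oxopropan-2-yl]-4,8-dimethylspiro[4.5]dec-7-en-9-yl 4-nitrobenzoate F10. Methanolysis with K2CO3 in MeOH then returns the route to 19.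

Step 4. The C4–H bond of 5 is both benzylic and allylic. Base formed during the reduction may move the vinyl group into conjugation, where it would be reduced, or may erode the configuration at C4. The fallback sets out from 5 and removes the allylic relationship before the reduction.
- Hydroboration of 5 with 9-BBN gives 9-[(3S)-3-(3-methoxyphenyl)butyl]-9-borabicyclo[3.3.1]nonane F11, which is coupled with vinyl bromide (PdCl2(dppf), K3PO4) to give 1-[(2S)-hex-5-en-2-yl]-3-methoxybenzene F12.
- Birch reduction gives 1-[(2S)-hex-5-en-2-yl]-5-methoxycyclohexa-1,4-diene F13.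
- Acid hydrolysis passes through 3-[(2S)-hex-5-en-2-yl]cyclohex-3-en-1-one F14 to 3-[(2S)-hex-5-en-2-yl]cyclohex-2-en-1-one F15.
- Cross-metathesis of F15 with methyl methacrylate (second-generation Grubbs catalyst, RuCl2(=CHPh)(PCy3)(H2IMes), CH2Cl2, 40 °C) gives the E-2-methylenoate and returns the route to 11.

Step 16. The silyl triflate and amine may enolise the α-branched aldehyde and erode C11, and the elimination may give some E alkene. The fallback sets out from 21 and builds the lactone on an alkyne, which avoids the aldol step and fixes the alkene geometry by the mode of ring closure.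
- Ohira–Bestmann homologation of 21 (dimethyl (1-diazo-2-oxopropyl)phosphonate, K2CO3, MeOH) gives (1R,4S,5S,9S)-1-[(2S)-but-3-yn-2-yl]-4,8-dimethylspiro[4.5]dec-7-en-9-ol F16.
- Steglich acylation with 22 gives (1R,4S,5S,9S)-1-[(2S)-but-3-yn-2-yl]-4,8-dimethylspiro[4.5]dec-7-en-9-yl 3-phenylpropanoate F17.
- Sonogashira coupling of F17 with (Z)-3-iodo-2-methylprop-2-enoic acid (PdCl2(PPh3)2, CuI, Et3N, MeCN) is followed in the same flask by 5-exo lactonisation of the carboxylate onto the alkyne by anti addition. This gives the Z-alkylidene butenolide and returns the route to 27.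

Further compounds
F1 | step 7 | methyl (2S)-2-[(1R,4S,5R)-4-methyl-7-oxospiro[4.5]decan-1-yl]propanoate | COC(=O)[C@@H](C)[C@H]1CC[C@H](C)[C@@]12CC(=O)CCC2
F2 | step 7 | lithium C7=C8 enolate of F1 | COC(=O)[C@@H](C)[C@H]1CC[C@H](C)[C@@]12CC(O[Li])=CCC2
F3 | step 9 | methyl (2R)-2-[(1R,4S,5R)-4,8-dimethyl-7-oxospiro[4.5]decan-1-yl]propanoate | COC(=O)[C@H](C)[C@H]1CC[C@H](C)[C@@]12CC(=O)C(C)CC2
F4 | step 9 | methyl (2R)-2-[(1R,4S,5R)-4,8-dimethyl-7-(trimethylsilyloxy)spiro[4.5]dec-7-en-1-yl]propanoate | COC(=O)[C@H](C)[C@H]1CC[C@H](C)[C@@]12CC(O[Si](C)(C)C)=C(C)CC2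
F5 | step 9 | methyl (2R)-2-[(1R,4S,5R)-4,8-dimethyl-7-oxospiro[4.5]dec-8-en-1-yl]propanoate | COC(=O)[C@H](C)[C@H]1CC[C@H](C)[C@@]12CC(=O)C(C)=CC2
F6 | step 9 | methyl (2R)-2-[(1R,4S,5R,8S,9S)-8,9-epoxy-4,8-dimethyl-7-oxospiro[4.5]decan-1-yl]propanoate | COC(=O)[C@H](C)[C@H]1CC[C@H](C)[C@@]12CC(=O)[C@@]3(C)O[C@H]3C2
F7 | step 9 | methyl (2R)-2-[(1R,4S,5S,9S)-9-hydroxy-4,8-dimethylspiro[4.5]dec-7-en-1-yl]propanoate | COC(=O)[C@H](C)[C@H]1CC[C@H](C)[C@@]12CC=C(C)[C@@H](O)C2
F8 | step 11 | methyl (2S)-2-[(1R,4S,5R,8R,9R)-8,9-epoxy-4,8-dimethyl-7-oxospiro[4.5]decan-1-yl]propanoate | COC(=O)[C@@H](C)[C@H]1CC[C@H](C)[C@@]12CC(=O)[C@]3(C)O[C@@H]3C2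
F9 | step 11 | methyl (2S)-2-[(1R,4S,5S,9R)-9-hydroxy-4,8-dimethylspiro[4.5]dec-7-en-1-yl]propanoate | COC(=O)[C@@H](C)[C@H]1CC[C@H](C)[C@@]12CC=C(C)[C@H](O)C2
F10 | step 11 | (1R,4S,5S,9S)-1-[(2S)-1-methoxy-1-oxopropan-2-yl]-4,8-dimethylspiro[4.5]dec-7-en-9-yl 4-nitrobenzoate | COC(=O)[C@@H](C)[C@H]1CC[C@H](C)[C@@]12CC=C(C)[C@@H](OC(=O)c3ccc(cc3)[N+](=O)[O-])C2
F11 | step 4 | 9-[(3S)-3-(3-methoxyphenyl)butyl]-9-borabicyclo[3.3.1]nonane | B1(CC[C@H](C)c2cccc(OC)c2)C3CCCC1CCC3
F12 | step 4 | 1-[(2S)-hex-5-en-2-yl]-3-methoxybenzene | C=CCC[C@H](C)c1cccc(OC)c1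
F13 | step 4 | 1-[(2S)-hex-5-en-2-yl]-5-methoxycyclohexa-1,4-diene | C=CCC[C@H](C)C1=CCC=C(OC)C1
F14 | step 4 | 3-[(2S)-hex-5-en-2-yl]cyclohex-3-en-1-one | C=CCC[C@H](C)C1=CCCC(=O)C1
F15 | step 4 | 3-[(2S)-hex-5-en-2-yl]cyclohex-2-en-1-one | C=CCC[C@H](C)C1=CC(=O)CCC1
F16 | step 16 | (1R,4S,5S,9S)-1-[(2S)-but-3-yn-2-yl]-4,8-dimethylspiro[4.5]dec-7-en-9-ol | C#C[C@@H](C)[C@H]1CC[C@H](C)[C@@]12CC=C(C)[C@@H](O)C2
F17 | step 16 | (1R,4S,5S,9S)-1-[(2S)-but-3-yn-2-yl]-4,8-dimethylspiro[4.5]dec-7-en-9-yl 3-phenylpropanoate | C#C[C@@H](C)[C@H]1CC[C@H](C)[C@@]12CC=C(C)[C@@H](OC(=O)CCc3ccccc3)C2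
A1 | alternative 1 | tert-butyldimethylsilyl ether of (2S)-2-[7-methyl-1-((E)-prop-1-enyl)spiro[2.4]heptan-4-yl]propan-1-ol, ring A configured as in the target | CC(C)(C)[Si](C)(C)OC[C@@H](C)[C@H]1CC[C@H](C)[C@@]12C(/C=C/C)C2
A2 | alternative 1 | 1-[(2S)-1-(tert-butyldimethylsilyloxy)propan-2-yl]-4,8-dimethylspiro[4.5]dec-7-en-9-one, C1, C4 and C5 configured as in the target | CC(C)(C)[Si](C)(C)OC[C@@H](C)[C@H]1CC[C@H](C)[C@@]12CC=C(C)C(=O)C2
A3 | alternative 2 | (2Z,6E)-3,7,11-trimethyl-12-(trimethylsilyl)dodeca-2,6,10-trien-1-yl acetate | CC(=O)OC/C=C(/C)CC/C=C(\C)CCC=C(C)C[Si](C)(C)C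
A4 | alternative 2 | 4,8-dimethyl-1-(prop-1-en-2-yl)spiro[4.5]dec-7-ene, C1, C4 and C5 configured as in the target | C=C(C)[C@H]1CC[C@H](C)[C@@]12CC=C(C)CC2
A5 | alternative 3 | 3-(1-hydroxy-2-methylcyclobutyl)cyclohex-2-en-1-one | O=C1C=C(CCC1)C1(O)CCC1C
A6 | alternative 3 | 4-methylspiro[4.5]decane-1,9-dione, C4 and C5 configured as in the target | O=C1CC[C@H](C)[C@@]12CCCC(=O)C2
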